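Which of elm, alder and oak holds the most target at the end?

1. which flask leads in amount of target, in percent of the substrate charged ("all alike" within 1.5 percentage points) (elm / alder / oak / all alike)
2. how much target is there at the end, in percent of the substrate charged: elm
3. how much target is there at the end, in percent of the substrate charged: alder
4. how much target is there at the end, in percent of the substrate charged: oak

| flask | substrate | reagent | catalyst | remark | time |
|---|---|---|---|---|---|
| autumn | 20 mM | 50 mM | 40 µM | run made earlier |  |
| noon | 20 mM | 70 mM | 40 µM | run made earlier |  |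
| spring | 20 mM | 110 mM | 40 µM | run made earlier |  |
| dusk | 20 mM | 50 mM | 20 µM | run made earlier |  |
| elm | 20 mM | 50.0 mM (fed, over 12 h) | 40 µM | all else is in the flask from the start; the feed brings no volume worth counting | 15 h |
| alder | 20 mM (fed, over 12 h) | 50.0 mM | 40 µM | all else is in the flask from the start; the feed brings no volume worth counting | 15 h |
| oak | 20 mM | 50.0 mM | 40 µM | everything together at the start | 15 h |

| run | time / h | target / % |
|---|---|---|
| autumn | 1.00 | 32.2 |
| autumn | 3.00 | 45.7 |
| autumn | 5.00 | 27.2 |
| autumn | 8.00 | 15.4 |
| autumn | 12.0 | 7.9 |
| autumn | 15.0 | 3.6 |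
| noon | 0.667 | 31.1 |
| noon | 2.00 | 43.4 |
| noon | 3.00 | 28.0 |
| noon | 5.00 | 9.8 |
| noon | 6.00 | 7.9 |
| noon | 10.0 | 0.6 |
| spring | 1.50 | 31.1 |
| spring | 3.00 | 5.9 |
| spring | 5.00 | 2.4 |
| spring | 6.00 | 0 |
| spring | 8.00 | 0 |
| spring | 10.0 | 0 |
| dusk | 0.833 | 13.0 |
| dusk | 2.50 | 26.1 |
| dusk | 4.00 | 27.6 |
| dusk | 6.00 | 26.1 |
| dusk | 10.0 | 14.5 |

(scatter of a reading: 1 percentage point)



I read the runs as a ladder of times. On the first rung substrate becomes target: autumn reads a peak of 45.7% at 3.00 h. By 5.00 h autumn's target is falling, and I take substrate, the limiting reagent, as gone there.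

On the next rung I read the fall as target taking up one more reagent. Let p be target as a fraction of the substrate charge. Once substrate is gone, reagent left, in substrate charges, is r = s + p, where s is the spare:

s = reagent charge over substrate charge, less two = 0.500

Then ln(r/p) climbs in a straight line. Autumn's readings give its slope:

slope = 0.166 h⁻¹

I call this the tail rate: the hourly climb of ln(r/p) at this spare, with substrate gone and no feed running. It is a reading, and its last point carries the scatter of 1 percentage point.

The last rungs are the feed, 12 h, and the time, 15 h. Elm, alder and oak have autumn's reagent charge and substrate charge, so once their feeds are in they have its spare. Oak is autumn's recipe, and autumn reads 3.6% at 15.0 h. Elm has 3.00 h after its feed, and that is tail if its substrate is gone by then. As my own trial I start elm there from autumn's peak, and the tail leaves: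

p = 20.5%

The forecast names elm: elm 16% (11% to 22%), alder 14.5% (10% to 20%), oak 4.5% (3% to 6%). My trial stands higher than its elm. Its words: “Elm and alder are close, with elm slightly ahead.”

The flask gives elm in the lead: elm 16.6%, alder 13.4%, oak 4.15%.

substrate + reagent + catalyst → target + catalyst, rate k1*[substrate]*[reagent]*[catalyst]/(1 + ([substrate]/sat1)) (0.558 mM, k = 2470 M⁻² s⁻¹); reagent + target → over-reaction product (k = 0.00437 M⁻¹ s⁻¹) In elm, target's half-life at the asked time is 3.3 h, longer than the 3.00 h after the feed. Elm stands at 33.2% target and 0% substrate at 12.0 h, and from that target the tail rate reckons 16.0%, against 16.6%. Alder holds 22.7% target and 2.70% substrate at 12.0 h; counting both as target, the tail rate gives 12.9%, against 13.4%.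

All runs were generated by integration for an exercise.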